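**Plan**

1. Retrosynthetic cuts, in this order: the senecioate C–O bond (Mitsunobu, inversion at C2), the side-chain C=C (cross-metathesis of an allyl group), the two epoxide C–O bonds (hydroxyl-directed epoxidation), the ring bond C1–C2 (alkenylchromium addition to an enal), C7=C8 (Wittig), and the bonds at the quaternary C5 (Johnson–Claisen).
2. Enabling feature: in the 12-oxabicyclo[9.1.0]dodecane core the methyl-bearing epoxide carbon C1 is bonded to the allylic carbinol C2. At the alkene oxidation level C1 is the sp2 carbon of an (E)-2-iodoalkene and C2 an enal carbonyl, so one carbonyl addition closes the 11-membered carbocycle, fixes the E alkene that becomes the trans-epoxide, and creates the hydroxyl that steers the epoxidation.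
3. Forward order: a C2–C7 aldehyde carrying the quaternary carbon is joined to a C8–C1 ylide to give the open chain; then the 11-membered ring, then the oxirane ring, then the ester, last the side chain.
4. Stereochemistry: one carbinol is set by CBS reduction and relayed to C5 by chair Claisen transfer; C2 is set by a chiral chromium complex in the ring closure; C1 and C11 are set together by oxygen delivery from the C2 hydroxyl (erythro); Mitsunobu inversion then gives the natural C2 configuration.
5. Helpers: the alkene oxidation level at C1/C11, the ethyl ester as masked C8 aldehyde, the unnatural C2 hydroxyl as directing group, and the allyl group as masked side chain; all are removed in steps 13 to 17.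

Key step: step 12

Remark: atom numbers in the text are those of the 12-oxabicyclo[9.1.0]dodecane core (C1 methyl-bearing epoxide carbon, C2 acyloxy carbon, C5 quaternary carbon, C8 formyl-bearing carbon, C11 epoxide CH); for step 12 the antipode of the oxazoline sulfonamide ligand that gives the 2R carbinol is assumed, its sense of induction to be assigned on a model coupling.

**Route**

Step 1
Reactants: 1 pent-1-en-4-yne
Product: 3 (1E)-1-iodo-2-methylpenta-1,4-diene, via alkenylalane 2 (not isolated)
Conditions: Me3Al (2 equiv), Cp2ZrCl2 (0.25 equiv), CH2Cl2, 0 to 23 °C; then I2, THF, −30 to 0 °C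
Reagents that add atoms: trimethylaluminium C[Al](C)C; iodine II
Why: Zirconium-catalysed carboalumination adds methyl and aluminium syn across the terminal alkyne with aluminium on the terminal carbon (the unactivated alkene is inert to Me3Al/Cp2ZrCl2), and iodinolysis of the C–Al bond with retention should give the E iodide; no stereocentre is formed.

Step 2
Reactants: 3 (1E)-1-iodo-2-methylpenta-1,4-diene; 4 2-[(tert-butyldimethylsilyl)oxy]-N-methoxy-N-methylacetamide
Product: 6 (3E)-1-[(tert-butyldimethylsilyl)oxy]-4-methylhepta-3,6-dien-2-one, via alkenyllithium 5 (not isolated)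
Conditions: t-BuLi (2.05 equiv), Et2O, −78 °C; then 4, −78 to 0 °C; aq. NH4Cl
Reagents that add atoms: none
Why: Lithium–iodine exchange proceeds with retention of alkene geometry, and the alkenyllithium acylates the Weinreb amide through a chelated tetrahedral adduct that collapses to the ketone only on work-up, so over-addition is avoided.

Step 3
Reactants: 6 (3E)-1-[(tert-butyldimethylsilyl)oxy]-4-methylhepta-3,6-dien-2-one
Product: 7 (2S,3E)-1-[(tert-butyldimethylsilyl)oxy]-4-methylhepta-3,6-dien-2-ol
Conditions: (S)-2-methyl-CBS-oxazaborolidine (0.2 equiv), catecholborane (1.8 equiv), toluene, −78 °C; then MeOH/H2O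
Reagents that add atoms: none
Why: Corey–Bakshi–Shibata reduction, in which the oxazaborolidine binds the ketone through the lone pair on the side of the small CH2OTBS group and delivers hydride from catecholborane (which does not hydroborate the alkenes at −78 °C) to one face; this should set the 2S carbinol, the stereocentre from which the quaternary carbon is relayed.

Step 4
Reactants: 7 (2S,3E)-1-[(tert-butyldimethylsilyl)oxy]-4-methylhepta-3,6-dien-2-ol; 8 1,1,1-triethoxyethane
Product: 10 ethyl (3R,4E)-6-[(tert-butyldimethylsilyl)oxy]-3-methyl-3-(prop-2-en-1-yl)hex-4-enoate, via ketene acetal 9 (not isolated)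
Conditions: 8 (6 equiv), EtCO2H (0.1 equiv), xylene, 140 °C, EtOH distilled off
Reagents that add atoms: none
Why: Johnson–Claisen rearrangement through a chair transition state with the carbinol hydrogen eclipsing the alkene (A(1,3) strain with the cis methyl group) and CH2OTBS equatorial, so the new C–C bond forms on the alkene face that carried the C–O bond; this should transfer the 2S configuration to the 3R quaternary carbon and give the E alkene.

Step 5
Reactants: 10 ethyl (3R,4E)-6-[(tert-butyldimethylsilyl)oxy]-3-methyl-3-(prop-2-en-1-yl)hex-4-enoate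
Product: 11 (3R,4E)-6-[(tert-butyldimethylsilyl)oxy]-3-methyl-3-(prop-2-en-1-yl)hex-4-enal
Conditions: diisobutylaluminium hydride (1.1 equiv), CH2Cl2, −78 °C; aq. potassium sodium tartrate
Reagents that add atoms: none
Why: Partial ester reduction at −78 °C stops at the tetrahedral aluminium hemiacetal, which releases the aldehyde on work-up; the quaternary carbon cannot epimerize.

Step 6
Reactants: 12 pent-3-yn-1-ol
Product: 13 5-chloropent-2-yne
Conditions: PPh3, N-chlorosuccinimide, CH2Cl2, 0 to 23 °C
Reagents that add atoms: N-chlorosuccinimide O=C1CCC(=O)N1Cl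
Why: Appel-type chlorination, in which chloride displaces the alkoxyphosphonium ion by SN2 at the primary carbon; chloride is chosen because it is inert to Cp2Zr(H)Cl in step 7.

Step 7
Reactants: 13 5-chloropent-2-yne
Product: 15 (2E)-5-chloro-2-iodopent-2-ene, via alkenylzirconocene 14 (not isolated)
Conditions: Cp2Zr(H)Cl (1.6 equiv), THF, 50 °C; then I2, 0 °C
Reagents that add atoms: iodine II
Why: Hydrozirconation adds Zr–H syn across the alkyne and, with excess reagent at 50 °C, the metal should equilibrate to the less hindered methyl-bearing carbon; iodinolysis with retention then gives the (E)-2-iodoalkene in which methyl and the chain are cis.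

Step 8
Reactants: 15 (2E)-5-chloro-2-iodopent-2-ene; 16 ethyl 2-(triphenyl-λ5-phosphanylidene)acetate
Product: 19 ethyl (5E)-6-iodo-2-(triphenyl-λ5-phosphanylidene)hept-5-enoate, via diiodide 17 (not isolated), via phosphonium iodide 18 (not isolated)
Conditions: NaI (1.2 equiv), MeCN, 80 °C; then aq. NaOH, CH2Cl2, 0 °C
Reagents that add atoms: none
Why: Finkelstein exchange gives the primary iodide 17, which C-alkylates the ester-stabilized ylide by SN2; deprotonation of the phosphonium salt 18 gives a stabilized α-substituted ylide, and the alkenyl iodide does not react.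

Step 9
Reactants: 11 (3R,4E)-6-[(tert-butyldimethylsilyl)oxy]-3-methyl-3-(prop-2-en-1-yl)hex-4-enal; 19 ethyl (5E)-6-iodo-2-(triphenyl-λ5-phosphanylidene)hept-5-enoate
Product: 20 ethyl (2E,5R,6E)-8-[(tert-butyldimethylsilyl)oxy]-2-[(3E)-4-iodopent-3-en-1-yl]-5-methyl-5-(prop-2-en-1-yl)octa-2,6-dienoate
Conditions: toluene, 100 °C
Reagents that add atoms: none
Why: Wittig olefination with a stabilized, α-branched ylide is reversible up to the oxaphosphetane and should give the E enoate, with the ester trans to the chain carbon on the aldehyde side, which is the geometry of the target enal.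

Step 10
Reactants: 20 ethyl (2E,5R,6E)-8-[(tert-butyldimethylsilyl)oxy]-2-[(3E)-4-iodopent-3-en-1-yl]-5-methyl-5-(prop-2-en-1-yl)octa-2,6-dienoate
Product: 21 ethyl (2E,5R,6E)-8-hydroxy-2-[(3E)-4-iodopent-3-en-1-yl]-5-methyl-5-(prop-2-en-1-yl)octa-2,6-dienoate
Conditions: Bu4NF, THF, 0 °C
Reagents that add atoms: none
Why: Fluoride-induced desilylation of the primary allylic silyl ether; the ethyl ester and the alkenyl iodide are inert to Bu4NF at 0 °C.

Step 11
Reactants: 21 ethyl (2E,5R,6E)-8-hydroxy-2-[(3E)-4-iodopent-3-en-1-yl]-5-methyl-5-(prop-2-en-1-yl)octa-2,6-dienoate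
Product: 22 ethyl (2E,5R,6E)-2-[(3E)-4-iodopent-3-en-1-yl]-5-methyl-8-oxo-5-(prop-2-en-1-yl)octa-2,6-dienoate
Conditions: MnO2 (20 equiv), CH2Cl2, 23 °C
Reagents that add atoms: none
Why: Allylic oxidation with MnO2 converts the primary allylic alcohol into the E enal without touching the other alkenes or the alkenyl iodide.

Step 12
Reactants: 22 ethyl (2E,5R,6E)-2-[(3E)-4-iodopent-3-en-1-yl]-5-methyl-8-oxo-5-(prop-2-en-1-yl)octa-2,6-dienoate
Product: 24 ethyl (1E,4R,5E,7R,8E)-7-hydroxy-4,8-dimethyl-4-(prop-2-en-1-yl)cycloundeca-1,5,8-triene-1-carboxylate, via alkenylchromium 23 (not isolated)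
Conditions: CrCl2 (4 equiv), N-[2-(4-isopropyl-4,5-dihydro-1,3-oxazol-2-yl)-6-methylphenyl]methanesulfonamide (single enantiomer, 4.4 equiv), Et3N (4.4 equiv), NiCl2 (0.1 equiv), THF, 23 °C, 22 added over 12 h (final 0.002 M); aq. work-up
Reagents that add atoms: none
Why: NiCl2 is reduced by CrCl2 to zerovalent nickel, which inserts into the C–I bond; transmetalation gives the alkenylchromium 23 with the E geometry retained, and this adds 1,2 to the enal carbonyl. The closest known reaction type is the Nozaki–Hiyama–Kishi macrocyclization of iodoalkene aldehydes to medium and large carbocycles, here in its ligand-controlled asymmetric form. The 11-membered ring closes in the 11-exo-trig mode at the aldehyde carbon, forming the C1–C2 bond of the target core. The new carbinol stereocentre (C2 of the core, C7 of 24) should be set 2R by the sulfonamide-bound chromium (reagent control), because the quaternary carbon is 1,4-remote and only tells methyl from allyl. The step needs aldehyde-over-ester chemoselectivity, 1,2- over 1,4-addition and ring closure over oligomerization: trivalent alkenylchromium species add neither to esters nor in the conjugate sense, which is why C8 is kept at the ester level. Slow addition at high dilution, helped by the three alkenes that remove torsional freedom from the 11-atom chain, should favour closure.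

Step 13
Reactants: 24 ethyl (1E,4R,5E,7R,8E)-7-hydroxy-4,8-dimethyl-4-(prop-2-en-1-yl)cycloundeca-1,5,8-triene-1-carboxylate
Product: 25 ethyl (1R,2R,3E,5R,7E,11R)-2-hydroxy-1,5-dimethyl-5-(prop-2-en-1-yl)-12-oxabicyclo[9.1.0]dodeca-3,7-diene-8-carboxylate
Conditions: VO(acac)2 (0.05 equiv), t-BuOOH (1.3 equiv), CH2Cl2, 0 °C
Reagents that add atoms: tert-butyl hydroperoxide CC(C)(C)OO
Why: Hydroxyl-directed epoxidation, in which the vanadium alkoxide of the C2 hydroxyl delivers oxygen to the electron-rich trisubstituted C1=C11 alkene on the face syn to the C–O bond, through the conformer with the hydroxyl near the alkene plane and the C2–C3 ring bond turned away from the C1 methyl group (A(1,2) strain); this should set C1 and C11 together, erythro to C2, while the enoate, disubstituted and terminal alkenes are left alone.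

Step 14
Reactants: 25 ethyl (1R,2R,3E,5R,7E,11R)-2-hydroxy-1,5-dimethyl-5-(prop-2-en-1-yl)-12-oxabicyclo[9.1.0]dodeca-3,7-diene-8-carboxylate
Product: 26 (1R,2R,3E,5R,7E,11R)-8-(hydroxymethyl)-1,5-dimethyl-5-(prop-2-en-1-yl)-12-oxabicyclo[9.1.0]dodeca-3,7-dien-2-ol
Conditions: diisobutylaluminium hydride (3.5 equiv), CH2Cl2, −78 °C; aq. potassium sodium tartrate
Reagents that add atoms: none
Why: The conjugated ester is reduced 1,2 to the allylic alcohol at −78 °C, where the trisubstituted epoxide next to the aluminium alkoxide should not be opened.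

Step 15
Reactants: 26 (1R,2R,3E,5R,7E,11R)-8-(hydroxymethyl)-1,5-dimethyl-5-(prop-2-en-1-yl)-12-oxabicyclo[9.1.0]dodeca-3,7-dien-2-ol
Product: 27 (1R,2R,3E,5R,7E,11R)-2-hydroxy-1,5-dimethyl-5-(prop-2-en-1-yl)-12-oxabicyclo[9.1.0]dodeca-3,7-diene-8-carbaldehyde
Conditions: TEMPO (0.1 equiv), PhI(OAc)2 (1.1 equiv), CH2Cl2, 23 °C
Reagents that add atoms: none
Why: Oxoammonium oxidation (TEMPO/PhI(OAc)2) is selective for the unhindered primary allylic alcohol over the secondary alcohol next to the epoxide and stops at the conjugated aldehyde.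

Step 16
Reactants: 27 (1R,2R,3E,5R,7E,11R)-2-hydroxy-1,5-dimethyl-5-(prop-2-en-1-yl)-12-oxabicyclo[9.1.0]dodeca-3,7-diene-8-carbaldehyde; 28 3-methylbut-2-enoic acid
Product: 29 (1S,2S,3E,5R,7E,11R)-8-formyl-1,5-dimethyl-5-(prop-2-en-1-yl)-12-oxabicyclo[9.1.0]dodeca-3,7-dien-2-yl 3-methylbut-2-enoate
Conditions: PPh3 (3 equiv), diisopropyl azodicarboxylate (3 equiv), 28 (3 equiv), toluene, 0 to 23 °C
Reagents that add atoms: none
Why: Mitsunobu esterification, in which the carboxylate displaces the alkoxyphosphonium group by SN2 with inversion, turning 2R into the natural 2S configuration as the ester is installed; the neighbouring epoxide disfavours ionization and the quaternary C5 blocks SN2' attack at C4.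

Step 17
Reactants: 29 (1S,2S,3E,5R,7E,11R)-8-formyl-1,5-dimethyl-5-(prop-2-en-1-yl)-12-oxabicyclo[9.1.0]dodeca-3,7-dien-2-yl 3-methylbut-2-enoate; 30 2-methylbut-3-en-2-ol
Product: 31 (1S,2S,3E,5R,7E,11R)-8-formyl-5-[(2E)-4-hydroxy-4-methylpent-2-en-1-yl]-1,5-dimethyl-12-oxabicyclo[9.1.0]dodeca-3,7-dien-2-yl 3-methylbut-2-enoate
Conditions: second-generation Hoveyda–Grubbs catalyst (0.1 equiv), 30 (10 equiv), CH2Cl2, 40 °C
Reagents that add atoms: none
Why: Olefin cross-metathesis between the only monosubstituted alkene and the hindered tertiary allylic alcohol should give the E side-chain alkene, because the other alkenes are trisubstituted, electron-poor or flanked by the quaternary carbon and do not enter the catalytic cycle.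

**Compound list**

1 | pent-1-en-4-yne | C=CCC#C | starting material
2 | dimethyl[(1E)-2-methylpenta-1,4-dien-1-yl]alumane | C=CC/C(C)=C/[Al](C)C | intermediate (not isolated)
3 | (1E)-1-iodo-2-methylpenta-1,4-diene | C=CC/C(C)=C/I | intermediate
4 | 2-[(tert-butyldimethylsilyl)oxy]-N-methoxy-N-methylacetamide | CON(C)C(=O)CO[Si](C)(C)C(C)(C)C | starting material
5 | [(1E)-2-methylpenta-1,4-dien-1-yl]lithium | C=CC/C(C)=C/[Li] | intermediate (not isolated)
6 | (3E)-1-[(tert-butyldimethylsilyl)oxy]-4-methylhepta-3,6-dien-2-one | C=CC/C(C)=C/C(=O)CO[Si](C)(C)C(C)(C)C | intermediate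
7 | (2S,3E)-1-[(tert-butyldimethylsilyl)oxy]-4-methylhepta-3,6-dien-2-ol | C=CC/C(C)=C/[C@H](O)CO[Si](C)(C)C(C)(C)C | intermediate
8 | 1,1,1-triethoxyethane (triethyl orthoacetate) | CCOC(C)(OCC)OCC | starting material
9 | tert-butyl{[(2S,3E)-2-[(1-ethoxyethenyl)oxy]-4-methylhepta-3,6-dien-1-yl]oxy}dimethylsilane | C=CC/C(C)=C/[C@H](OC(=C)OCC)CO[Si](C)(C)C(C)(C)C | intermediate (not isolated)
10 | ethyl (3R,4E)-6-[(tert-butyldimethylsilyl)oxy]-3-methyl-3-(prop-2-en-1-yl)hex-4-enoate | CC(C)(C)[Si](C)(C)OC/C=C/[C@](C)(CC=C)CC(=O)OCC | intermediate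
11 | (3R,4E)-6-[(tert-butyldimethylsilyl)oxy]-3-methyl-3-(prop-2-en-1-yl)hex-4-enal | CC(C)(C)[Si](C)(C)OC/C=C/[C@](C)(CC=C)CC=O | intermediate
12 | pent-3-yn-1-ol | CC#CCCO | starting material
13 | 5-chloropent-2-yne | CC#CCCCl | intermediate
14 | chloridobis(cyclopentadienyl)[(2E)-5-chloropent-2-en-2-yl]zirconium (rings drawn σ-bonded) | C/C(=C\CCCl)[Zr](Cl)(C1C=CC=C1)C1C=CC=C1 | intermediate (not isolated)
15 | (2E)-5-chloro-2-iodopent-2-ene | C/C(I)=C\CCCl | intermediate
16 | ethyl 2-(triphenyl-λ5-phosphanylidene)acetate | CCOC(=O)C=P(c1ccccc1)(c1ccccc1)c1ccccc1 | starting material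
17 | (2E)-2,5-diiodopent-2-ene | C/C(I)=C\CCI | intermediate (not isolated)
18 | [(5E)-1-ethoxy-6-iodo-1-oxohept-5-en-2-yl]triphenylphosphonium iodide | CCOC(=O)C(CC/C=C(\C)I)[P+](c1ccccc1)(c1ccccc1)c1ccccc1.[I-] | intermediate (not isolated)
19 | ethyl (5E)-6-iodo-2-(triphenyl-λ5-phosphanylidene)hept-5-enoate | CCOC(=O)C(CC/C=C(\C)I)=P(c1ccccc1)(c1ccccc1)c1ccccc1 | intermediate
20 | ethyl (2E,5R,6E)-8-[(tert-butyldimethylsilyl)oxy]-2-[(3E)-4-iodopent-3-en-1-yl]-5-methyl-5-(prop-2-en-1-yl)octa-2,6-dienoate | CC(C)(C)[Si](C)(C)OC/C=C/[C@](C)(CC=C)C/C=C(/C(=O)OCC)CC/C=C(\C)I | intermediate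
21 | ethyl (2E,5R,6E)-8-hydroxy-2-[(3E)-4-iodopent-3-en-1-yl]-5-methyl-5-(prop-2-en-1-yl)octa-2,6-dienoate | OC/C=C/[C@](C)(CC=C)C/C=C(/C(=O)OCC)CC/C=C(\C)I | intermediate
22 | ethyl (2E,5R,6E)-2-[(3E)-4-iodopent-3-en-1-yl]-5-methyl-8-oxo-5-(prop-2-en-1-yl)octa-2,6-dienoate | O=C/C=C/[C@](C)(CC=C)C/C=C(/C(=O)OCC)CC/C=C(\C)I | intermediate
23 | ethyl (2E,5R,6E)-2-[(3E)-4-(dichlorochromio)pent-3-en-1-yl]-5-methyl-8-oxo-5-(prop-2-en-1-yl)octa-2,6-dienoate (ligand on chromium omitted) | O=C/C=C/[C@](C)(CC=C)C/C=C(/C(=O)OCC)CC/C=C(\C)[Cr](Cl)Cl | intermediate (not isolated)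
24 | ethyl (1E,4R,5E,7R,8E)-7-hydroxy-4,8-dimethyl-4-(prop-2-en-1-yl)cycloundeca-1,5,8-triene-1-carboxylate | O[C@@H]1/C=C/[C@](C)(CC=C)C/C=C(/C(=O)OCC)CC/C=C1\C | intermediate
25 | ethyl (1R,2R,3E,5R,7E,11R)-2-hydroxy-1,5-dimethyl-5-(prop-2-en-1-yl)-12-oxabicyclo[9.1.0]dodeca-3,7-diene-8-carboxylate | O[C@@H]1/C=C/[C@](C)(CC=C)C/C=C(/C(=O)OCC)CC[C@H]2O[C@]12C | intermediate
26 | (1R,2R,3E,5R,7E,11R)-8-(hydroxymethyl)-1,5-dimethyl-5-(prop-2-en-1-yl)-12-oxabicyclo[9.1.0]dodeca-3,7-dien-2-ol | O[C@@H]1/C=C/[C@](C)(CC=C)C/C=C(/CO)CC[C@H]2O[C@]12C | intermediate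
27 | (1R,2R,3E,5R,7E,11R)-2-hydroxy-1,5-dimethyl-5-(prop-2-en-1-yl)-12-oxabicyclo[9.1.0]dodeca-3,7-diene-8-carbaldehyde | O[C@@H]1/C=C/[C@](C)(CC=C)C/C=C(/C=O)CC[C@H]2O[C@]12C | intermediate
28 | 3-methylbut-2-enoic acid | CC(C)=CC(=O)O | starting material
29 | (1S,2S,3E,5R,7E,11R)-8-formyl-1,5-dimethyl-5-(prop-2-en-1-yl)-12-oxabicyclo[9.1.0]dodeca-3,7-dien-2-yl 3-methylbut-2-enoate | CC(C)=CC(=O)O[C@H]1/C=C/[C@](C)(CC=C)C/C=C(/C=O)CC[C@H]2O[C@]12C | intermediate
30 | 2-methylbut-3-en-2-ol | C=CC(C)(C)O | starting material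
31 | (1S,2S,3E,5R,7E,11R)-8-formyl-5-[(2E)-4-hydroxy-4-methylpent-2-en-1-yl]-1,5-dimethyl-12-oxabicyclo[9.1.0]dodeca-3,7-dien-2-yl 3-methylbut-2-enoate | CC(C)=CC(=O)O[C@H]1/C=C/[C@](C)(C/C=C/C(C)(C)O)C/C=C(/C=O)CC[C@H]2O[C@]12C | target

**Step count and risks**

Total step count: 17. Longest linear sequence: 14 steps (steps 1 to 5 and 9 to 17).

Step 12. What may go wrong: weak facial control by the chromium-bound ligand in the ring-forming carbonyl addition, so that both C2 epimers form (the remote quaternary carbon gives no help), together with oligomerization if closure is slow. Fallback: the route sets out from enal 22, which is cyclized without ligand (CrCl2, NiCl2 cat., DMSO, high dilution) to 24 and its carbinol epimer. MnO2 in CH2Cl2 oxidizes both to the cross-conjugated macrocyclic dienone ethyl (1E,4R,5E,8E)-4,8-dimethyl-7-oxo-4-(prop-2-en-1-yl)cycloundeca-1,5,8-triene-1-carboxylate F1. Corey–Bakshi–Shibata reduction of this ketone with (S)-2-methyl-CBS-oxazaborolidine and catecholborane, in which the α-methyl-substituted alkenyl arm should act as the large group, returns the route at 24.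

Step 16. What may go wrong: slow SN2 displacement at C2, which is flanked by the fully substituted epoxide carbon, so that elimination or ester formation with retention takes over. Fallback: the route sets out from enal 22 and the ring is closed with the antipodal ligand (or the dienone F1 is reduced with the (R)-oxazaborolidine) to the epimeric dienol ethyl (1E,4R,5E,7S,8E)-7-hydroxy-4,8-dimethyl-4-(prop-2-en-1-yl)cycloundeca-1,5,8-triene-1-carboxylate F2. Diisobutylaluminium hydride at −78 °C gives the diol (1S,2E,6E,9R,10E)-6-(hydroxymethyl)-2,9-dimethyl-9-(prop-2-en-1-yl)cycloundeca-2,6,10-trien-1-ol F3. TEMPO/PhI(OAc)2 gives the hydroxy enal (1E,4R,5E,7S,8E)-7-hydroxy-4,8-dimethyl-4-(prop-2-en-1-yl)cycloundeca-1,5,8-triene-1-carbaldehyde F4. Acylation with acid 28 (dicyclohexylcarbodiimide, 4-dimethylaminopyridine, CH2Cl2), which keeps the carbinol configuration, gives the ester (1S,2E,6E,9R,10E)-6-formyl-2,9-dimethyl-9-(prop-2-en-1-yl)cycloundeca-2,6,10-trien-1-yl 3-methylbut-2-enoate F5. A Shi epoxidation (D-fructose-derived ketone, KHSO5, K2CO3, MeCN/dimethoxymethane/aqueous buffer, 0 °C) should then oxidize the only electron-rich trisubstituted alkene from the face fixed by the reagent and return the route at 29.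

Step 8. What may go wrong: sluggish C-alkylation of the stabilized ylide by the unactivated primary iodide, with elimination to the diene and incomplete conversion. Fallback: the route sets out from 15, which alkylates the sodium salt of triethyl phosphonoacetate (NaH, NaI, dimethylformamide, 60 °C) to the phosphonate ethyl (5E)-2-(diethoxyphosphoryl)-6-iodohept-5-enoate F6. A Horner–Wadsworth–Emmons reaction of this phosphonate with aldehyde 11 (LiCl, 1,8-diazabicyclo[5.4.0]undec-7-ene, MeCN) should give the E enoate after chromatographic removal of the minor Z isomer, and the route is rejoined at 20.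

Further compounds
F1 | step 12 | ethyl (1E,4R,5E,8E)-4,8-dimethyl-7-oxo-4-(prop-2-en-1-yl)cycloundeca-1,5,8-triene-1-carboxylate | O=C1/C=C/[C@](C)(CC=C)C/C=C(/C(=O)OCC)CC/C=C1\C
F2 | step 16 | ethyl (1E,4R,5E,7S,8E)-7-hydroxy-4,8-dimethyl-4-(prop-2-en-1-yl)cycloundeca-1,5,8-triene-1-carboxylate | O[C@H]1/C=C/[C@](C)(CC=C)C/C=C(/C(=O)OCC)CC/C=C1\C
F3 | step 16 | (1S,2E,6E,9R,10E)-6-(hydroxymethyl)-2,9-dimethyl-9-(prop-2-en-1-yl)cycloundeca-2,6,10-trien-1-ol | O[C@H]1/C=C/[C@](C)(CC=C)C/C=C(/CO)CC/C=C1\C
F4 | step 16 | (1E,4R,5E,7S,8E)-7-hydroxy-4,8-dimethyl-4-(prop-2-en-1-yl)cycloundeca-1,5,8-triene-1-carbaldehyde | O[C@H]1/C=C/[C@](C)(CC=C)C/C=C(/C=O)CC/C=C1\C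
F5 | step 16 | (1S,2E,6E,9R,10E)-6-formyl-2,9-dimethyl-9-(prop-2-en-1-yl)cycloundeca-2,6,10-trien-1-yl 3-methylbut-2-enoate | CC(C)=CC(=O)O[C@H]1/C=C/[C@](C)(CC=C)C/C=C(/C=O)CC/C=C1\C
F6 | step 8 | ethyl (5E)-2-(diethoxyphosphoryl)-6-iodohept-5-enoate | CCOC(=O)C(CC/C=C(\C)I)P(=O)(OCC)OCC
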